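## Structural features

Selaginellin A (19, C34H24O3) has no stereocentre. Ring A is a benzene with four contiguous substituents: methyl at C1, a (4-hydroxyphenyl)ethynyl group at C2, the exocyclic carbon C7 at C3 and a 4-hydroxyphenyl ring at C4; C5 and C6 carry hydrogen. C7 is a fully substituted sp2 carbon joining ring A, a phenyl ring and a cyclohexa-2,5-dien-1-one ring, i.e. a p-quinone methide (fuchsone) unit. That dienone ring is symmetric, so the C7=C bond has no E/Z descriptor. No stereocentres adjoin one another in the target; the only sp3 centres on the route (three carbinols and the two ring carbons of the cycloadduct) are racemic and transient. The fragile groups are the quinone methide (electrophilic at C7, reversibly protonated to a triarylmethyl cation that sits ortho to an alkyne and an aryl ring), the diarylalkyne and the two free phenols. The real difficulty is the regiodefined assembly of the 1,2,3,4-tetrasubstituted ring A and the crowding of C7 between two ortho substituents. The key step uses the fact that C4–C5–C6–C1 is a butadiene with aryl and methyl termini and that C2–C3 is one triple bond of a conjugated diynone. The carbonyl carbon of that diynone is C7 and its second triple bond is already the C2 alkyne.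

## Logic of the disconnections

19 ⇒ 17 (through 18). No skeletal bond is cut. The C7=C bond of the quinone methide is traced back to a C7–OH bond and the three O–H bonds to acetal-protected oxygens. The quinone methide is the most reactive part and should appear last; the carbinol with its para-oxygenated aryl ring is its latent form. The gain is a neutral, chromatographable triarylmethanol whose four oxygen functions are unmasked by one reagent. The forward step must cleave three acetals and ionize C7 without letting the cation attack the ortho aryl ring or the alkyne.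

17 ⇒ 16. The C7–phenyl bond is cut. The unsubstituted ring is the simplest aryl nucleophile, and its removal leaves C7 as a ketone carbonyl, which is exactly the activating group the cycloaddition needs. A ring and the racemic carbinol centre disappear. The forward addition must reach a doubly ortho-flanked diaryl ketone and leave the neighbouring alkyne alone.

16 ⇒ 6 + 14 (through 15). Ring A bonds C1–C2 and C3–C4 are cut. This splits the arene into a four-carbon unit with methyl and aryl at its ends and a two-carbon unit carrying the C7 carbonyl and the alkyne, so one orientation rule places all four substituents. The tetrasubstituted arene becomes two linear, achiral fragments of similar size. The forward step must put the acyl-bearing carbon next to the aryl terminus, must use only the carbonyl-conjugated triple bond, and the adduct must be dehydrogenated without harm to the acetals or the remaining alkyne.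

14 ⇒ 13 ⇒ 9 + 11 (through 12). First the ketone is taken back to the alcohol, because the diynone is the least stable compound before the key step and is best made last. Then the C(sp)–C(aryl) bond at the far end of the diyne is cut, a standard palladium/copper coupling site. The aryl partner 11 is simple. The forward coupling must generate and consume the terminal diyne in one flask.

9 ⇒ 7 + 2 (through 8). The bond between the carbinol carbon and the diyne is cut. The four-carbon diyne is available as a stable bis-silylated solid in which one silyl group can be exchanged for lithium. The diyne arrives in one piece and free butadiyne never exists. The forward step must stop at mono-desilylation.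

6 ⇒ 2 + 3 (through 4 and 5). The double bond next to the aryl ring (the future C4–C5 bond of ring A) is cut. A carbonyl olefination joins a four-carbon phosphonium salt to the same aldehyde that serves the diynone, so both key-step partners come from one protected aldehyde. The forward step must deliver the (E,E)-diene, the only geometry that reaches the s-cis form easily.

2 ⇒ 1 and 11 ⇒ 10. The O–CH2 acetal bonds are cut. The methoxymethyl ether survives organolithiums, carbonate, MnO2, heat and DDQ and leaves with mild acid in the last step. The starting materials become two bulk phenols. The alkylating agent should be generated and consumed in solution.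

## Other disconnections considered

Alternative 1: The cut is at ring A bonds C1–C6 and C4–C5, so the unsubstituted edge is added last. The fully substituted pyranone A1 already carries methyl, arylethynyl, ester and aryl in ring A order. It would add the enol ether A2 across its C3 and C6 positions in an inverse-demand [4+2] reaction. The bridged lactone would then undergo decarboxylative cycloreversion and lose the alkoxy group as its alcohol to give benzoate A3.
- In its favour: C5 and C6 both carry hydrogen, so either orientation of A2 gives the same arene and the substituent order is fixed by the pyranone. On regiocontrol this plan is better than the chosen one. It also needs no oxidant.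
- Against it here: A1 is a dense heterocycle whose own synthesis should cost about as much as that of 14. A donor-substituted pyranone is a sluggish diene, and its pendent alkyne is a competing 2π partner. A3 holds C7 at the carboxylate level, so two different aryl groups must be added in turn to a doubly ortho-flanked ester, with a stop at the ketone. The methyl ethers call for Lewis-acid demethylation next to the alkyne and the ionizable C7.
- Comparison: both plans are cycloaddition–aromatization sequences. The chosen plan delivers C7 as a ketone with one aryl group already attached and uses acetals that leave with mild acid. Alternative 1 should be several steps longer.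

Alternative 2: The cuts are C3–C4 and C1–C6, with the C2–alkyne bond cut later. Under amine catalysis the central carbon of diketone A4 would add to enal A5, and the ethyl-ketone α-carbon would close onto the aldehyde. Oxidative dehydrogenation of the cyclohexenone would then give phenol ketone A6.
- In its favour: the partners are cheap and stable, no polyyne is heated, and the constitution of ring A follows from the connectivity of the partners. On safety it is better than the chosen plan and on regiochemical certainty at least equal. On paper it is also shorter: annulation, sulfonylation of the phenol, alkynylation, aryl addition and deprotection.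
- Against it here: the alkyne must be installed by coupling at a position flanked by methyl and aroyl groups. The Michael adduct of a 1,3-diketone and an enal may rest as a cyclic hemiacetal or fragment by retro-Claisen cleavage instead of closing the carbocycle. Methyl ether cleavage returns at the end unless the enal is remade with acetals.
- Comparison: the mechanism is ionic and stepwise and depends on chemoselectivity among several enolizable sites, against one pericyclic event in the chosen plan. The chosen plan carries the alkyne in and avoids a late hindered coupling. The last C–C bond at C7 is formed in an equivalent way in both.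

Alternative 3: The cuts are the C4–aryl and C3–C7 bonds; ring A is bought and no ring is formed. Fluoroarene A7 would be metallated at C3, between fluorine and the alkynyl group, and lose fluoride to give the aryne. The aryl Grignard reagent A8 would add at C4, and the resulting C3 arylmagnesium would be trapped by benzophenone A9 to give carbinol A10, which is the same compound as 17.
- In its favour: three simple pieces and one flask reach the penultimate intermediate, with no ring construction and no oxidant. On convergence and step economy this plan is better than the chosen one, and protecting groups and end-game are identical.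
- Against it here: the direction of addition to the 3-alkynyl aryne rests on the modest inductive and distortion bias of the alkynyl group. Metallation could also occur at C5. A8 adds directly to A9, so the ketone must be introduced only after the aryne has been consumed. The doubly flanked arylmagnesium at C3 must then attack a diaryl ketone faster than it is protonated.
- Comparison: this is a polar organometallic cascade with three selectivity demands, against one frontier-orbital-controlled orientation in the chosen plan. The chosen plan is longer but has fewer simultaneous selectivity demands, and its main one, the orientation of the cycloaddition, follows a well-understood rule.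

Key step: step 7

Remark on the chemistry: the precursor and product structures of the key step map atom for atom onto ring A of 19 (carbonyl carbon = C7, distal triple bond = C2 alkyne) and need no correction. Rotation about the aryl–aryl and aryl–C7 bonds is taken to be fast.

Remark on safety: chloromethyl methyl ether is made and used in solution, free butadiyne is never formed, the terminal diyne 12 is never isolated, and the diynone 14 is heated only in dilute solution with an inhibitor.

## Route

Step 1
Reactants: 1 4-hydroxybenzaldehyde
Product: 2 4-(methoxymethoxy)benzaldehyde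
Conditions: CH2(OMe)2, AcCl, ZnBr2 (0.01 mol %), toluene, rt; then 1, i-Pr2NEt, 0 °C → rt; aq. NH4Cl
Reagents that add atoms: chloromethyl methyl ether COCCl, made in the flask from dimethoxymethane COCOC and acetyl chloride CC(=O)Cl
Why: O-alkylation of the phenoxide by the chloro ether (Williamson-type protection); the reagent arises by ZnBr2-catalysed exchange, is never handled neat, and the surplus is destroyed by the aqueous quench.

Step 2
Reactants: 2 4-(methoxymethoxy)benzaldehyde; 3 [(2E)-but-2-en-1-yl]triphenylphosphonium bromide
Product: 6 1-(methoxymethoxy)-4-[(1E,3E)-penta-1,3-dien-1-yl]benzene, via crotylidene ylide 4 (not isolated), via (1Z,3E)-diene isomer 5 (not isolated)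
Conditions: 3, n-BuLi, THF, −78 → 0 °C; 2, −78 °C → rt; hexane, filter; then I2 (5 mol %), hexane, rt, daylight; aq. Na2S2O3
Reagents that add atoms: none
Why: Wittig olefination with a semi-stabilized allylic ylide should give a mixture of geometries at the new double bond; reversible addition of iodine atoms then funnels all isomers into the thermodynamically preferred (1E,3E)-diene.

Step 3
Reactants: 7 1,4-bis(trimethylsilyl)buta-1,3-diyne; 2 4-(methoxymethoxy)benzaldehyde
Product: 9 racemic 1-[4-(methoxymethoxy)phenyl]-5-(trimethylsilyl)penta-2,4-diyn-1-ol, via lithium (trimethylsilyl)butadiynide 8 (not isolated)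
Conditions: 7 (1.2 equiv), MeLi·LiBr (1.1 equiv), THF, −78 °C → rt; then 2 (1.0 equiv), −78 → 0 °C; aq. NH4Cl
Reagents that add atoms: none
Why: Methyllithium cleaves one C–Si bond selectively (mono-desilylation, the monoanion resists a second attack) and the acetylide undergoes 1,2-addition to the aldehyde; the carbinol centre forms racemic and is removed in step 6.

Step 4
Reactants: 10 4-iodophenol
Product: 11 1-iodo-4-(methoxymethoxy)benzene
Conditions: CH2(OMe)2, AcCl, ZnBr2 (0.01 mol %), toluene, rt; then 10, i-Pr2NEt, 0 °C → rt; aq. NH4Cl
Reagents that add atoms: chloromethyl methyl ether COCCl, made in the flask from dimethoxymethane COCOC and acetyl chloride CC(=O)Cl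
Why: Same Williamson-type acetal protection as step 1; the aryl iodide is inert to these conditions.

Step 5
Reactants: 9 racemic 1-[4-(methoxymethoxy)phenyl]-5-(trimethylsilyl)penta-2,4-diyn-1-ol; 11 1-iodo-4-(methoxymethoxy)benzene
Product: 13 racemic 1,5-bis[4-(methoxymethoxy)phenyl]penta-2,4-diyn-1-ol, via terminal diynol 12 (not isolated)
Conditions: Pd(PPh3)4 (3 mol %), CuI (5 mol %), K2CO3 (2.5 equiv), MeOH/THF 1:1, degassed, Ar, rt → 40 °C
Reagents that add atoms: none
Why: Carbonate-mediated methanolysis of the alkynyl C–Si bond releases the terminal diyne in the presence of the catalysts, where Sonogashira coupling with the aryl iodide should consume it at once; exclusion of oxygen suppresses Glaser dimerization.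

Step 6
Reactants: 13 racemic 1,5-bis[4-(methoxymethoxy)phenyl]penta-2,4-diyn-1-ol
Product: 14 1,5-bis[4-(methoxymethoxy)phenyl]penta-2,4-diyn-1-one
Conditions: activated MnO2 (15 equiv), CH2Cl2, rt; filter through Celite
Reagents that add atoms: none
Why: MnO2 oxidation is selective for the doubly activated (benzylic and propargylic) alcohol and is neutral, so the acetals and the new conjugate acceptor should survive; 14 is kept cold and dark in solution and used directly.

Step 7
Reactants: 6 1-(methoxymethoxy)-4-[(1E,3E)-penta-1,3-dien-1-yl]benzene; 14 1,5-bis[4-(methoxymethoxy)phenyl]penta-2,4-diyn-1-one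
Product: 16 [4-(methoxymethoxy)phenyl]{6-[4-(methoxymethoxy)phenyl]-2-{[4-(methoxymethoxy)phenyl]ethynyl}-3-methylphenyl}methanone, via cis-cyclohexa-1,4-diene adduct 15 (not isolated)
Conditions: 6 (1.5 equiv), 14 (1.0 equiv), BHT (5 mol %), toluene (0.5 M), 110 °C, sealed vessel, Ar; then rt, DDQ (1.7 equiv), same flask
Reagents that add atoms: none
Why: This is a thermal, concerted but asynchronous Diels–Alder reaction of normal electron demand: the s-cis form of 6 adds suprafacially across the triple bond of 14 that is conjugated to the carbonyl group, forming C1–C2 and C3–C4 and closing ring A by intermolecular [4+2] annulation of a four-carbon and a two-carbon component. The closest known reaction type is the cycloaddition of 1-aryl-1,3-dienes to alkynyl ketones followed by quinone dehydrogenation of the 1,4-cyclohexadiene. The 4-alkoxyphenyl group raises the HOMO coefficient at the remote, methyl-bearing diene terminus, which bonds first to the β-carbon of the ynone, while the developing positive charge sits on the benzylic terminus that closes onto the α-carbon; the aroyl group should therefore end up beside the aryl group and the alkynyl group beside the methyl group (ortho rule). Only the proximal triple bond is activated by the carbonyl group, so the distal, aryl-capped triple bond should remain as the target alkyne. The two sp3 centres of 15 (C1 and C4) are set cis by suprafacial addition to the (E,E)-diene and the adduct is racemic, but both C–H bonds are doubly allylic, DDQ should remove hydride and then a proton at room temperature, and neither centre survives in 16. The DDQ charge allows for the quinone that surplus diene consumes. BHT, moderate dilution and an inert atmosphere limit radical polymerization, and the acid-free medium keeps the three acetals intact.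

Step 8
Reactants: 16 [4-(methoxymethoxy)phenyl]{6-[4-(methoxymethoxy)phenyl]-2-{[4-(methoxymethoxy)phenyl]ethynyl}-3-methylphenyl}methanone
Product: 17 racemic [4-(methoxymethoxy)phenyl]{6-[4-(methoxymethoxy)phenyl]-2-{[4-(methoxymethoxy)phenyl]ethynyl}-3-methylphenyl}(phenyl)methanol
Conditions: PhLi (2 equiv), THF, −78 → −20 °C; aq. NH4Cl at −20 °C
Reagents that add atoms: phenyllithium [Li]c1ccccc1
Why: 1,2-Addition of an aryllithium to a non-enolizable diaryl ketone; phenyllithium is small and reactive enough for the flanked carbonyl and low temperature keeps it from the alkyne; the carbinol centre forms racemic, which is immaterial because it becomes trigonal in step 9.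

Step 9
Reactants: 17 racemic [4-(methoxymethoxy)phenyl]{6-[4-(methoxymethoxy)phenyl]-2-{[4-(methoxymethoxy)phenyl]ethynyl}-3-methylphenyl}(phenyl)methanol
Product: 19 selaginellin A, 4-{[6-(4-hydroxyphenyl)-2-[(4-hydroxyphenyl)ethynyl]-3-methylphenyl](phenyl)methylidene}cyclohexa-2,5-dien-1-one, via triphenol carbinol 18 (not isolated)
Conditions: conc. aq. HCl (10 equiv), MeOH/THF 2:1, rt → 40 °C; then aq. NaHCO3
Reagents that add atoms: none
Why: Acid-catalysed acetal cleavage (methanol carries the methoxymethyl groups off as dimethoxymethane) frees the three phenols, the triarylmethanol ionizes to a 4-hydroxyphenyl-stabilized cation, and loss of the phenolic proton on neutralization should give the p-quinone methide (fuchsone formation by dehydration of a 4-hydroxytriarylmethanol); no stereo-element arises because the dienone ring is symmetric.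

## Compound list

1 | 4-hydroxybenzaldehyde | Oc1ccc(C=O)cc1 | starting material
2 | 4-(methoxymethoxy)benzaldehyde | COCOc1ccc(C=O)cc1 | intermediate
3 | [(2E)-but-2-en-1-yl]triphenylphosphonium bromide | C/C=C/C[P+](c1ccccc1)(c1ccccc1)c1ccccc1.[Br-] | starting material
4 | [(2E)-but-2-en-1-ylidene]triphenyl-λ5-phosphane | C/C=C/C=P(c1ccccc1)(c1ccccc1)c1ccccc1 | intermediate (not isolated)
5 | 1-(methoxymethoxy)-4-[(1Z,3E)-penta-1,3-dien-1-yl]benzene, in admixture with 6 | C/C=C/C=C\c1ccc(OCOC)cc1 | intermediate (not isolated)
6 | 1-(methoxymethoxy)-4-[(1E,3E)-penta-1,3-dien-1-yl]benzene | C/C=C/C=C/c1ccc(OCOC)cc1 | intermediate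
7 | 1,4-bis(trimethylsilyl)buta-1,3-diyne | C[Si](C)(C)C#CC#C[Si](C)(C)C | starting material
8 | lithium 4-(trimethylsilyl)buta-1,3-diyn-1-ide | [Li]C#CC#C[Si](C)(C)C | intermediate (not isolated)
9 | racemic 1-[4-(methoxymethoxy)phenyl]-5-(trimethylsilyl)penta-2,4-diyn-1-ol | OC(C#CC#C[Si](C)(C)C)c1ccc(OCOC)cc1 | intermediate
10 | 4-iodophenol | Oc1ccc(I)cc1 | starting material
11 | 1-iodo-4-(methoxymethoxy)benzene | COCOc1ccc(I)cc1 | intermediate
12 | racemic 1-[4-(methoxymethoxy)phenyl]penta-2,4-diyn-1-ol | OC(C#CC#C)c1ccc(OCOC)cc1 | intermediate (not isolated)
13 | racemic 1,5-bis[4-(methoxymethoxy)phenyl]penta-2,4-diyn-1-ol | OC(C#CC#Cc1ccc(OCOC)cc1)c1ccc(OCOC)cc1 | intermediate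
14 | 1,5-bis[4-(methoxymethoxy)phenyl]penta-2,4-diyn-1-one | O=C(C#CC#Cc1ccc(OCOC)cc1)c1ccc(OCOC)cc1 | intermediate
15 | racemic [4-(methoxymethoxy)phenyl]{(3,6-cis)-6-[4-(methoxymethoxy)phenyl]-2-{[4-(methoxymethoxy)phenyl]ethynyl}-3-methylcyclohexa-1,4-dien-1-yl}methanone (one enantiomer drawn) | C[C@H]1C=C[C@@H](c2ccc(OCOC)cc2)C(C(=O)c2ccc(OCOC)cc2)=C1C#Cc1ccc(OCOC)cc1 | intermediate (not isolated)
16 | [4-(methoxymethoxy)phenyl]{6-[4-(methoxymethoxy)phenyl]-2-{[4-(methoxymethoxy)phenyl]ethynyl}-3-methylphenyl}methanone | Cc1ccc(-c2ccc(OCOC)cc2)c(C(=O)c2ccc(OCOC)cc2)c1C#Cc1ccc(OCOC)cc1 | intermediate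
17 | racemic [4-(methoxymethoxy)phenyl]{6-[4-(methoxymethoxy)phenyl]-2-{[4-(methoxymethoxy)phenyl]ethynyl}-3-methylphenyl}(phenyl)methanol | Cc1ccc(-c2ccc(OCOC)cc2)c(C(O)(c2ccccc2)c2ccc(OCOC)cc2)c1C#Cc1ccc(OCOC)cc1 | intermediate
18 | racemic {6-(4-hydroxyphenyl)-2-[(4-hydroxyphenyl)ethynyl]-3-methylphenyl}(4-hydroxyphenyl)(phenyl)methanol | Cc1ccc(-c2ccc(O)cc2)c(C(O)(c2ccccc2)c2ccc(O)cc2)c1C#Cc1ccc(O)cc1 | intermediate (not isolated)
19 | selaginellin A, 4-{[6-(4-hydroxyphenyl)-2-[(4-hydroxyphenyl)ethynyl]-3-methylphenyl](phenyl)methylidene}cyclohexa-2,5-dien-1-one | Cc1ccc(-c2ccc(O)cc2)c(C(=C2C=CC(=O)C=C2)c2ccccc2)c1C#Cc1ccc(O)cc1 | target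

## Step count and least certain steps

Total: 9 steps. Longest linear sequence: 7 steps (steps 1, 3, 5, 6, 7, 8, 9).

Step 7 (key step). The cycloaddition at a fully substituted triple bond may be slow, so that thermal oligomerization of the diynone and the diene outruns ring formation. The orientation may also erode, because the methyl group at the other diene terminus and the alkynyl group on the β-carbon work against the aryl/acyl bias, and some addition at the distal triple bond is possible. A calorimetric check of 14 should precede any scale-up. The fallback sets out from 2, 6 and 11 and comes back at 16. It uses a dienophile with a single triple bond and introduces the alkyne after ring A is made.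
- Ethynylmagnesium bromide adds to 2 to give racemic 1-[4-(methoxymethoxy)phenyl]prop-2-yn-1-ol F1.
- NBS with catalytic AgNO3 in acetone brominates the alkyne terminus to racemic 3-bromo-1-[4-(methoxymethoxy)phenyl]prop-2-yn-1-ol F2, and MnO2 oxidizes this to 3-bromo-1-[4-(methoxymethoxy)phenyl]prop-2-yn-1-one F3.
- This compact, more electron-poor ynone should add to 6 in toluene at lower temperature with the same carbonyl-directed orientation. The racemic cis adduct {2-bromo-6-[4-(methoxymethoxy)phenyl]-3-methylcyclohexa-1,4-dien-1-yl}[4-(methoxymethoxy)phenyl]methanone F4 is dehydrogenated by DDQ in the same flask to {2-bromo-6-[4-(methoxymethoxy)phenyl]-3-methylphenyl}[4-(methoxymethoxy)phenyl]methanone F5.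
- Separately, 11 is coupled with ethynyltrimethylsilane (Pd(PPh3)2Cl2, CuI, Et3N) to {[4-(methoxymethoxy)phenyl]ethynyl}trimethylsilane F6, which K2CO3 in MeOH converts to 1-ethynyl-4-(methoxymethoxy)benzene F7.
- Copper-free Sonogashira coupling of F5 with F7 (Pd(MeCN)2Cl2, XPhos, Cs2CO3, MeCN, 80 °C) returns to 16.

Step 5. Oxidative dimerization and base- or copper-induced decomposition of the liberated terminal diyne may compete with a slow oxidative addition into the electron-rich aryl iodide. The fallback sets out from 8 (made from 7 as in step 3), 11 and 2 and comes back at 13. It never forms a terminal diyne and uses no copper.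
- ZnCl2 transmetallates 8 to chloro[4-(trimethylsilyl)buta-1,3-diyn-1-yl]zinc F8.
- Negishi coupling of F8 with 11 (Pd(PPh3)4, THF, rt) gives {[4-(methoxymethoxy)phenyl]buta-1,3-diyn-1-yl}trimethylsilane F9.
- MeLi·LiBr cleaves the remaining C–Si bond to lithium 4-[4-(methoxymethoxy)phenyl]buta-1,3-diyn-1-ide F10, which adds to 2 at −78 °C to give 13.

Step 8. Addition may stall at a carbonyl group shielded by two ortho substituents and deactivated by the para-alkoxy group. On warming, excess phenyllithium or the new tertiary alkoxide may attack the neighbouring triple bond. The fallback sets out from 8, 11 and 6 and comes back at 17. It exchanges the roles of the two aryl groups on C7, so that a more electrophilic benzoyl ketone receives the oxygenated aryl nucleophile.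
- 8 adds to benzaldehyde to give racemic 1-phenyl-5-(trimethylsilyl)penta-2,4-diyn-1-ol F11.
- Under the conditions of step 5 this passes through racemic 1-phenylpenta-2,4-diyn-1-ol F12 and couples with 11 to racemic 5-[4-(methoxymethoxy)phenyl]-1-phenylpenta-2,4-diyn-1-ol F13.
- MnO2 gives 5-[4-(methoxymethoxy)phenyl]-1-phenylpenta-2,4-diyn-1-one F14.
- Cycloaddition with 6 as in step 7 gives the racemic cis adduct {6-[4-(methoxymethoxy)phenyl]-2-{[4-(methoxymethoxy)phenyl]ethynyl}-3-methylcyclohexa-1,4-dien-1-yl}(phenyl)methanone F15, and DDQ gives {6-[4-(methoxymethoxy)phenyl]-2-{[4-(methoxymethoxy)phenyl]ethynyl}-3-methylphenyl}(phenyl)methanone F16.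
- Iodine–lithium exchange on 11 (n-BuLi, THF, −78 °C) gives [4-(methoxymethoxy)phenyl]lithium F17, which adds to F16 to give 17.

Step 9. Under acid the triarylmethyl cation may be captured by the ortho aryl ring or the alkyne (Friedel–Crafts-type closure). The freed phenols may be hydroxymethylated by formaldehyde equivalents, and methanol may be retained at C7. The fallback sets out from 16 and comes back at 18. It moves the acid treatment to the ketone stage, where no cation can form, and ends with fluoride.
- HCl in MeOH/THF converts 16 into (4-hydroxyphenyl){6-(4-hydroxyphenyl)-2-[(4-hydroxyphenyl)ethynyl]-3-methylphenyl}methanone F18.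
- TBSCl and imidazole in DMF give the corresponding tris(tert-butyldimethylsilyl) ether F19.
- Phenyllithium adds as in step 8 to give the racemic tris(silyl) carbinol F20.
- Bu4NF buffered with acetic acid in THF at 0 °C releases 18, which should lose water to 19 on gentle warming with a trace of acetic acid.

## Further compounds

F1 | step 7 | racemic 1-[4-(methoxymethoxy)phenyl]prop-2-yn-1-ol | OC(C#C)c1ccc(OCOC)cc1
F2 | step 7 | racemic 3-bromo-1-[4-(methoxymethoxy)phenyl]prop-2-yn-1-ol | OC(C#CBr)c1ccc(OCOC)cc1
F3 | step 7 | 3-bromo-1-[4-(methoxymethoxy)phenyl]prop-2-yn-1-one | O=C(C#CBr)c1ccc(OCOC)cc1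
F4 | step 7 | racemic {(3,6-cis)-2-bromo-6-[4-(methoxymethoxy)phenyl]-3-methylcyclohexa-1,4-dien-1-yl}[4-(methoxymethoxy)phenyl]methanone (one enantiomer drawn; not isolated) | C[C@H]1C=C[C@@H](c2ccc(OCOC)cc2)C(C(=O)c2ccc(OCOC)cc2)=C1Br
F5 | step 7 | {2-bromo-6-[4-(methoxymethoxy)phenyl]-3-methylphenyl}[4-(methoxymethoxy)phenyl]methanone | Cc1ccc(-c2ccc(OCOC)cc2)c(C(=O)c2ccc(OCOC)cc2)c1Br
F6 | step 7 | {[4-(methoxymethoxy)phenyl]ethynyl}trimethylsilane | COCOc1ccc(C#C[Si](C)(C)C)cc1
F7 | step 7 | 1-ethynyl-4-(methoxymethoxy)benzene | C#Cc1ccc(OCOC)cc1
F8 | step 5 | chloro[4-(trimethylsilyl)buta-1,3-diyn-1-yl]zinc (not isolated) | Cl[Zn]C#CC#C[Si](C)(C)C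
F9 | step 5 | {[4-(methoxymethoxy)phenyl]buta-1,3-diyn-1-yl}trimethylsilane | COCOc1ccc(C#CC#C[Si](C)(C)C)cc1
F10 | step 5 | lithium 4-[4-(methoxymethoxy)phenyl]buta-1,3-diyn-1-ide (not isolated) | [Li]C#CC#Cc1ccc(OCOC)cc1
F11 | step 8 | racemic 1-phenyl-5-(trimethylsilyl)penta-2,4-diyn-1-ol | OC(C#CC#C[Si](C)(C)C)c1ccccc1
F12 | step 8 | racemic 1-phenylpenta-2,4-diyn-1-ol (not isolated) | OC(C#CC#C)c1ccccc1
F13 | step 8 | racemic 5-[4-(methoxymethoxy)phenyl]-1-phenylpenta-2,4-diyn-1-ol | OC(C#CC#Cc1ccc(OCOC)cc1)c1ccccc1
F14 | step 8 | 5-[4-(methoxymethoxy)phenyl]-1-phenylpenta-2,4-diyn-1-one | O=C(C#CC#Cc1ccc(OCOC)cc1)c1ccccc1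
F15 | step 8 | racemic {(3,6-cis)-6-[4-(methoxymethoxy)phenyl]-2-{[4-(methoxymethoxy)phenyl]ethynyl}-3-methylcyclohexa-1,4-dien-1-yl}(phenyl)methanone (one enantiomer drawn; not isolated) | C[C@H]1C=C[C@@H](c2ccc(OCOC)cc2)C(C(=O)c2ccccc2)=C1C#Cc1ccc(OCOC)cc1
F16 | step 8 | {6-[4-(methoxymethoxy)phenyl]-2-{[4-(methoxymethoxy)phenyl]ethynyl}-3-methylphenyl}(phenyl)methanone | Cc1ccc(-c2ccc(OCOC)cc2)c(C(=O)c2ccccc2)c1C#Cc1ccc(OCOC)cc1
F17 | step 8 | [4-(methoxymethoxy)phenyl]lithium (not isolated) | [Li]c1ccc(OCOC)cc1
F18 | step 9 | (4-hydroxyphenyl){6-(4-hydroxyphenyl)-2-[(4-hydroxyphenyl)ethynyl]-3-methylphenyl}methanone | Cc1ccc(-c2ccc(O)cc2)c(C(=O)c2ccc(O)cc2)c1C#Cc1ccc(O)cc1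
F19 | step 9 | (4-{[tert-butyl(dimethyl)silyl]oxy}phenyl){6-(4-{[tert-butyl(dimethyl)silyl]oxy}phenyl)-2-[(4-{[tert-butyl(dimethyl)silyl]oxy}phenyl)ethynyl]-3-methylphenyl}methanone | Cc1ccc(-c2ccc(O[Si](C)(C)C(C)(C)C)cc2)c(C(=O)c2ccc(O[Si](C)(C)C(C)(C)C)cc2)c1C#Cc1ccc(O[Si](C)(C)C(C)(C)C)cc1
F20 | step 9 | racemic (4-{[tert-butyl(dimethyl)silyl]oxy}phenyl){6-(4-{[tert-butyl(dimethyl)silyl]oxy}phenyl)-2-[(4-{[tert-butyl(dimethyl)silyl]oxy}phenyl)ethynyl]-3-methylphenyl}(phenyl)methanol | Cc1ccc(-c2ccc(O[Si](C)(C)C(C)(C)C)cc2)c(C(O)(c2ccccc2)c2ccc(O[Si](C)(C)C(C)(C)C)cc2)c1C#Cc1ccc(O[Si](C)(C)C(C)(C)C)cc1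
A1 | alternative 1 | ethyl 2-(4-methoxyphenyl)-4-[(4-methoxyphenyl)ethynyl]-5-methyl-6-oxo-6H-pyran-3-carboxylate | CCOC(=O)C1=C(c2ccc(OC)cc2)OC(=O)C(C)=C1C#Cc1ccc(OC)cc1
A2 | alternative 1 | butyl vinyl ether | C=COCCCC
A3 | alternative 1 | ethyl 6-(4-methoxyphenyl)-2-[(4-methoxyphenyl)ethynyl]-3-methylbenzoate | CCOC(=O)c1c(-c2ccc(OC)cc2)ccc(C)c1C#Cc1ccc(OC)cc1
A4 | alternative 2 | 1-phenylpentane-1,3-dione | CCC(=O)CC(=O)c1ccccc1
A5 | alternative 2 | (2E)-3-(4-methoxyphenyl)prop-2-enal | COc1ccc(/C=C/C=O)cc1
A6 | alternative 2 | [2-hydroxy-6-(4-methoxyphenyl)-3-methylphenyl](phenyl)methanone | Cc1ccc(-c2ccc(OC)cc2)c(C(=O)c2ccccc2)c1O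
A7 | alternative 3 | 4-fluoro-2-{[4-(methoxymethoxy)phenyl]ethynyl}-1-methylbenzene | Cc1ccc(F)cc1C#Cc1ccc(OCOC)cc1
A8 | alternative 3 | bromo[4-(methoxymethoxy)phenyl]magnesium | COCOc1ccc([Mg]Br)cc1
A9 | alternative 3 | [4-(methoxymethoxy)phenyl](phenyl)methanone | COCOc1ccc(C(=O)c2ccccc2)cc1
A10 | alternative 3 | racemic [4-(methoxymethoxy)phenyl]{6-[4-(methoxymethoxy)phenyl]-2-{[4-(methoxymethoxy)phenyl]ethynyl}-3-methylphenyl}(phenyl)methanol | Cc1ccc(-c2ccc(OCOC)cc2)c(C(O)(c2ccccc2)c2ccc(OCOC)cc2)c1C#Cc1ccc(OCOC)cc1
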